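(The data were computed with constants of no real substance; the scatter is artificial.)

No reading in the alder or larch run counts chains, so a length cannot be read off them, and we reckon by the balance of initiator.

common to all: initiator 0.75 mol%

|  | free monomer | remark | time |
|---|---|---|---|
| alder | 44 mM | run made earlier |  |
| larch | 120 mM | run made earlier |  |
| spring | 30 mM |  | 20 min |
| midnight | 100 mM |  | 20 min |

| run | time / min | monomer in chains / % | free monomer / % |
|---|---|---|---|
| alder | 0.833 | 1.5 | 98.5 |
| alder | 2.00 | 7.8 | 91.6 |
| alder | 4.00 | 27.5 | 72.3 |
| alder | 6.00 | 48.5 | 52.6 |
| alder | 8.00 | 65.5 | 35.0 |
| alder | 12.0 | 85.9 | 13.9 |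
| alder | 15.0 | 94.1 | 7.6 |
| larch | 2.00 | 42.1 | 57.8 |
| larch | 4.00 | 81.6 | 17.1 |
| larch | 6.00 | 95.1 | 5.0 |
| larch | 8.00 | 98.5 | 1.1 |
| larch | 10.0 | 100.0 | 0.7 |
| larch | 12.0 | 100.6 | 0.9 |
| larch | 15.0 | 99.8 | 0 |

(standard deviation of a reading: 0.5 percentage points)

* which of the two ends with the longer chains by the average number of monomer units in a chain (chains begun, living or dead) ("neither" if they lie within 10%) (spring / midnight / neither)
* average number of monomer units in a chain (chains begun, living or dead) at the end, spring
* average number of monomer units in a chain (chains begun, living or dead) at the end, midnight

- the average divides the monomer in chains by the number of chains begun, living and dead together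
- candidate steps: 2 living end -> dead end; free monomer + living end -> monomer in chains + living end; free monomer + initiator -> living end + monomer in chains
- the earlier runs do not show the number of chains; that part of a forecast is a guess

1. Each chain begun takes one initiator. With X the share of the free monomer charge in chains and φ the share of the initiator charge used, the length is L·X/φ, where L = 133 is the free monomer charged per initiator charged.
2. At equal loading, with ends lost slowly, concentration times time serves as the clock. Larch at 2.00 min has 42.1% in chains, and alder at the matching 5.45 min interpolates to 42.8%.
3. So spring matches alder at 13.6 min, giving X = 90.4%, while midnight matches larch at 16.7 min, so we take X as one.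
4. Setting φ to one gives 120 for spring and 133 for midnight, and those are the lengths we commit to as floors.
5. That φ is the weak link, since the curves give a product of two rate constants and not φ. If φ is small, new ends per unit of monomer in chains fall as ends multiply, so φ grows as the root of X and spring's length is 0.951 of midnight's, a gap below 10%. We say neither, with lengths above the floors by an unread factor.

The forecast, holding that “ends are long-lived and termination is barely detectable”, gives 142, 155 and neither.

    2 living end → dead end (k = 190 /M/min)
    free monomer + living end → monomer in chains + living end, rate k2*[living end]*[free monomer] (k = 4500 /M/min)
    free monomer + initiator → living end + monomer in chains (k = 0.670 /M/min)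

The flask gives 664 for spring and 694 for midnight, so the answer is neither. Midnight keeps 80.8% of its initiator at 20.0 min. With X near one, L over its length puts φ at 19.2% there. The neighbouring flask, midnight with initiator at 0.45 mol%, has L = 222 and length 914, so φ is 24.3%, and it keeps 76% of its initiator.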